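**Strategy.** The seven-membered ring of the cis-hydroazulene is read as a five-carbon chain C6–C7–C8–C8a–C3a, whose central C8 bears the exocyclic carbon, closed by the two-carbon unit C5–C4(Me)2. A rhodium-catalysed (5+2) cycloaddition of propyne with a ring-fused vinylcyclopropane lactone therefore forms C5–C6 and C4–C3a at once and sets the cis ring fusion by retention. It leaves the lactone carbonyl as the future methylidene carbon and the lactone oxygen as a handle for a tertiary radical at C1. That radical is added to a 5-menthyloxybutenolide, and the adduct is ring-expanded to the acetoxylated δ-lactone.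

Key step: step 5

Remark on numbering: the bicycle carries azulene numbers in every intermediate (C1 methyl-bearing quaternary carbon, C3a/C8a ring fusion, C4 gem-dimethyl carbon, C8 methylidene-bearing carbon); the six-membered lactone carries pyranone numbers (O1, C2 carbonyl, C3–C6).
Assumption: (S)-(+)-linalool of high enantiomeric purity and (5S)-5-(d-menthyloxy)furan-2(5H)-one are taken as commercial; the latter is otherwise made from 5-hydroxyfuran-2(5H)-one and (+)-menthol.

**Step 1**
Reactants: 1 (S)-(+)-linalool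
Product: 2 (S)-1-methylcyclopent-2-en-1-ol
Conditions: second-generation Grubbs catalyst (H2IMes)(PCy3)Cl2Ru=CHPh (1 mol %), CH2Cl2, rt
Reagents that add atoms: none
Why: Ring-closing metathesis of the 1,6-diene expels 2-methylpropene and leaves the tertiary carbinol stereocentre untouched, which later relays its configuration to the ring fusion.

**Step 2**
Reactants: 2 (S)-1-methylcyclopent-2-en-1-ol; 3 but-3-enoic acid
Product: 4 (S)-1-methylcyclopent-2-en-1-yl but-3-enoate
Conditions: DCC, DMAP (10 mol %), CH2Cl2, 0 °C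
Reagents that add atoms: none
Why: Steglich esterification acylates the tertiary allylic alcohol under nearly neutral conditions, without ionising the carbinol centre and with the β,γ-double bond of the acid kept in place at low temperature.

**Step 3**
Reactants: 4 (S)-1-methylcyclopent-2-en-1-yl but-3-enoate
Product: 5 (S)-1-methylcyclopent-2-en-1-yl 2-diazobut-3-enoate
Conditions: p-ABSA, DBU, MeCN, 0 °C; used at once
Reagents that add atoms: 4-acetamidobenzenesulfonyl azide, CC(=O)Nc1ccc(cc1)S(=O)(=O)N=[N+]=[N-]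
Why: Regitz diazo transfer onto the vinylogously activated α-position gives the vinyldiazoacetate, which is kept cold and used directly to suppress electrocyclisation to the pyrazole.

**Step 4**
Reactants: 5 (S)-1-methylcyclopent-2-en-1-yl 2-diazobut-3-enoate
Product: 6 (1S)-4-ethenyl-1-methyl-2-oxatricyclo[3.2.1.0(4,8)]octan-3-one
Conditions: Rh2(OAc)4 (1 mol %), CH2Cl2, slow addition, 0 °C → rt
Reagents that add atoms: none
Why: Intramolecular cyclopropanation by the rhodium vinylcarbenoid is forced by the ester tether onto the ring face that carries the oxygen, so C8a, C3a and C8 are set from the (S)-carbinol carbon and the vinyl group ends up exo.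

**Step 5**
Reactants: 6 (1S)-4-ethenyl-1-methyl-2-oxatricyclo[3.2.1.0(4,8)]octan-3-one; 7 propyne
Product: 8 lactone of (1S,3aR,8aS)-1-hydroxy-1,4-dimethyl-1,2,3,3a,6,8a-hexahydroazulene-8-carboxylic acid
Conditions: [Rh(CO)2Cl]2 (5 mol %), propyne (5 equiv), ClCH2CH2Cl, 70 °C, sealed tube
Reagents that add atoms: none
Why: Monovalent rhodium binds the exo vinyl group of 6 and inserts into the adjoining cyclopropane bond C8–C3a to give a σ-alkyl/π-allyl rhodacyclohexene, propyne inserts at the allyl terminus C6 (bond C6–C5) and C(sp3)–C(sp2) reductive elimination then joins C3a to C4. The closest known reaction is the rhodium-catalysed intermolecular (5+2) cycloaddition of 1-substituted vinylcyclopropanes with alkynes. The seven-membered ring is closed in the reductive elimination from an eight-membered rhodacycle, that is as a metal-mediated (5+2) cycloaddition and not as an ionic or radical ring closure, and the lactone and cyclopentane rings are carried through unchanged. No new stereocentre is created, but C3a changes partner with retention (C–C to C–Rh to C–C on the same face), so the cis ring fusion is controlled by the cis-fused cyclopropane and, through the lactone tether of step 4, by the (S)-carbinol carbon C1. Two selectivities are needed: cleavage of C8–C3a rather than C8–C8a, which the fully substituted C1 next to C8a and the strain of the bridged lactone that the other cleavage would create should secure, and placement of the methyl-bearing alkyne carbon on C3a, which is expected because the alkyne substituent stays remote from the first-formed C6–C5 bond in the insertion step.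

**Step 6**
Reactants: 8 lactone of (1S,3aR,8aS)-1-hydroxy-1,4-dimethyl-1,2,3,3a,6,8a-hexahydroazulene-8-carboxylic acid
Product: 10 lactone of (1S,3aR,8aS)-1-hydroxy-1,4,4-trimethyl-1,2,3,3a,4,5,6,8a-octahydroazulene-8-carboxylic acid, via sulfonylhydrazide 9 (not isolated)
Conditions: Fe(acac)3 (50 mol %), PhSiH3, CH2=NNHSO2(n-C8H17), THF/MeOH, rt; then MeOH, 65 °C
Reagents that add atoms: formaldehyde octane-1-sulfonylhydrazone, C=NNS(=O)(=O)CCCCCCCC
Why: Hydrogen-atom-transfer hydromethylation (Mukaiyama-type radical hydrofunctionalisation) turns only the electron-rich trisubstituted alkene into the tertiary C4 radical, which adds to the hydrazone carbon, and thermal loss of sulfinate and N2 leaves the second methyl group on a carbon that is not a stereocentre.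

**Step 7**
Reactants: 10 lactone of (1S,3aR,8aS)-1-hydroxy-1,4,4-trimethyl-1,2,3,3a,4,5,6,8a-octahydroazulene-8-carboxylic acid
Product: 11 lactol of 10
Conditions: i-Bu2AlH (1.1 equiv), CH2Cl2, −78 °C
Reagents that add atoms: none
Why: Half-reduction of the unsaturated γ-lactone should stop at the lactol, the cyclic hemiacetal of the C8 enal with the C1 hydroxyl.

**Step 8**
Reactants: 11 lactol of 10
Product: 14 (1S,3aR,8aS)-1,4,4-trimethyl-8-methylidenedecahydroazulen-1-ol, via tosylhydrazone 12 (not isolated), via allylic diazene 13 (not isolated)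
Conditions: TsNHNH2, EtOH, rt; then catecholborane, CHCl3, 0 °C; then NaOAc·3H2O, 60 °C
Reagents that add atoms: none
Why: Alkene-transposing reduction of the α,β-unsaturated tosylhydrazone gives an allylic diazene that loses N2 by a retro-ene 1,5-hydrogen shift, which moves the double bond to the exocyclic position without ever activating the primary carbon toward ether formation with the neighbouring tertiary hydroxyl.

**Step 9**
Reactants: 14 (1S,3aR,8aS)-1,4,4-trimethyl-8-methylidenedecahydroazulen-1-ol
Product: 16 cesium oxalate of 14, via methyl oxalate 15 (not isolated)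
Conditions: ClCOCO2Me, Et3N, DMAP (cat.), CH2Cl2, 0 °C; then CsOH·H2O (1 equiv), THF/H2O, rt
Reagents that add atoms: methyl chlorooxoacetate, COC(=O)C(Cl)=O; cesium hydroxide, [Cs+].[OH-]
Why: Acylation of the tertiary alcohol followed by selective saponification of the unhindered methyl ester gives the bench-stable cesium oxalate that serves as the tertiary radical precursor.

**Step 10**
Reactants: 16 cesium oxalate of 14; 17 (5S)-5-{[(1S,2R,5S)-2-isopropyl-5-methylcyclohexyl]oxy}furan-2(5H)-one
Product: 18 (4R,5S)-5-(d-menthyloxy)-4-[(1R,3aR,8aS)-1,4,4-trimethyl-8-methylidenedecahydroazulen-1-yl]dihydrofuran-2(3H)-one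
Conditions: Ir[dF(CF3)ppy]2(dtbbpy)PF6 (1 mol %), blue LEDs, DME/DMF 3:1, H2O (10 equiv), 60 °C
Reagents that add atoms: none
Why: Photoredox oxidation and double decarboxylation of the oxalate give the planar C1 radical, which in a Giese addition reacts on its face anti to the C8a–C8 bond with the butenolide face anti to the menthyloxy group, so the quaternary C1 and the adjacent lactone carbon are set together.

**Step 11**
Reactants: 18 (4R,5S)-5-(d-menthyloxy)-4-(hydroazulenyl)dihydrofuran-2(3H)-one
Product: 19 (3R,4R,5S)-3-{[(4-methoxybenzyl)oxy]methyl}-5-(d-menthyloxy)-4-(hydroazulenyl)dihydrofuran-2(3H)-one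
Conditions: LiN(i-Pr)2, THF, −78 °C; then 4-MeOC6H4CH2OCH2Cl, −78 → −40 °C
Reagents that add atoms: 4-methoxybenzyl chloromethyl ether, COc1ccc(COCCl)cc1
Why: Alkylation of the lactone enolate takes place anti to the very large neighbouring substituent and should give the 3,4-trans product, which is also the thermodynamic one.

**Step 12**
Reactants: 19 (3R,4R,5S)-3-{[(4-methoxybenzyl)oxy]methyl}-5-(d-menthyloxy)-4-(hydroazulenyl)dihydrofuran-2(3H)-one
Product: 21 (3R,4R)-3-{[(4-methoxybenzyl)oxy]methyl}-4-(hydroazulenyl)dihydrofuran-2(3H)-one, via hydroxy carboxylate 20 (not isolated)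
Conditions: KOH, NaBH4, EtOH/H2O, 0 °C → rt; then aq. HCl to pH 2
Reagents that add atoms: none
Why: Saponification of the pseudo-ester releases menthol and the aldehyde, which is reduced as it forms, and acidification closes the lactone onto the new primary hydroxyl with both stereocentres unchanged.

**Step 13**
Reactants: 21 (3R,4R)-3-{[(4-methoxybenzyl)oxy]methyl}-4-(hydroazulenyl)dihydrofuran-2(3H)-one
Product: 24 (4R,5R)-4-{[(4-methoxybenzyl)oxy]methyl}-5-(hydroazulenyl)tetrahydro-2H-pyran-2-one, via dibromomethyl ketone 22 (not isolated), via ynolate 23 (not isolated)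
Conditions: CH2Br2, lithium 2,2,6,6-tetramethylpiperidide, THF, −78 °C; LiN(SiMe3)2; n-BuLi, −78 °C → rt; then HCl/Et2O, −78 °C → rt
Reagents that add atoms: dibromomethane, BrCBr
Why: Kowalski ester homologation: dibromomethyllithium adds to the lactone, bromine–lithium exchange on the derived dibromoenolate triggers a 1,2-shift of the α-carbon with retention to give an ynolate, and the ketene formed on protonation is captured by the tethered hydroxyl as the ring-enlarged δ-lactone.

**Step 14**
Reactants: 24 (4R,5R)-4-{[(4-methoxybenzyl)oxy]methyl}-5-(hydroazulenyl)tetrahydro-2H-pyran-2-one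
Product: 25 (3R,4R,5R)-3-hydroxy-4-{[(4-methoxybenzyl)oxy]methyl}-5-(hydroazulenyl)tetrahydro-2H-pyran-2-one
Conditions: KN(SiMe3)2, THF, −78 °C; 2-(phenylsulfonyl)-3-phenyloxaziridine; then AcOH
Reagents that add atoms: 2-(phenylsulfonyl)-3-phenyloxaziridine, O=S(=O)(N1OC1c1ccccc1)c1ccccc1
Why: Enolate hydroxylation (Davis oxidation) should occur anti to the adjacent C4 substituent and give the 3,4-trans α-hydroxy lactone.

**Step 15**
Reactants: 25 (3R,4R,5R)-3-hydroxy-4-{[(4-methoxybenzyl)oxy]methyl}-5-(hydroazulenyl)tetrahydro-2H-pyran-2-one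
Product: 26 (3R,4R,5R)-3-hydroxy-4-(hydroxymethyl)-5-(hydroazulenyl)tetrahydro-2H-pyran-2-one
Conditions: DDQ, CH2Cl2/pH 7 buffer, 0 °C; used at once
Reagents that add atoms: none
Why: Oxidative cleavage of the 4-methoxybenzyl ether under neutral conditions frees the primary alcohol without translactonisation and without touching the exocyclic alkene.

**Step 16**
Reactants: 26 (3R,4R,5R)-3-hydroxy-4-(hydroxymethyl)-5-(hydroazulenyl)tetrahydro-2H-pyran-2-one
Product: 27 (3S,4R,5R)-3-acetoxy-4-(acetoxymethyl)-5-[(1R,3aR,8aS)-1,4,4-trimethyl-8-methylidenedecahydroazulen-1-yl]tetrahydro-2H-pyran-2-one (target)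
Conditions: AcOH (6 equiv), PPh3, DIAD, toluene, 0 °C → rt
Reagents that add atoms: acetic acid, CC(=O)O
Why: Double Mitsunobu esterification acetylates the primary alcohol and replaces the secondary α-hydroxyl by acetate with inversion (SN2 at the carbon next to the carbonyl), which gives the 3,4-cis diacetate.

**Compound list**
1 | (S)-(+)-linalool, (3S)-3,7-dimethylocta-1,6-dien-3-ol | CC(C)=CCC[C@](C)(O)C=C | starting material
2 | (S)-1-methylcyclopent-2-en-1-ol | C[C@@]1(O)C=CCC1 | intermediate
3 | but-3-enoic acid | C=CCC(=O)O | starting material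
4 | (S)-1-methylcyclopent-2-en-1-yl but-3-enoate | C[C@@]1(OC(=O)CC=C)C=CCC1 | intermediate
5 | (S)-1-methylcyclopent-2-en-1-yl 2-diazobut-3-enoate | C[C@@]1(OC(=O)C(=[N+]=[N-])C=C)C=CCC1 | intermediate
6 | (1S)-4-ethenyl-1-methyl-2-oxatricyclo[3.2.1.0(4,8)]octan-3-one; cyclopropane (C8, C8a, C3a) fused to the cyclopentane on the face of the lactone oxygen, vinyl exo | C=C[C@]12[C@@H]3CC[C@](C)(OC1=O)[C@H]23 | intermediate
7 | propyne | CC#C | starting material
8 | lactone of (1S,3aR,8aS)-1-hydroxy-1,4-dimethyl-1,2,3,3a,6,8a-hexahydroazulene-8-carboxylic acid (cis-fused, C4=C5 and C7=C8) | CC1=CCC=C2C(=O)O[C@@]3(C)CC[C@@H]1[C@@H]23 | intermediate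
9 | lactone 8 carrying H at C5 and CH2NHNHSO2(n-octyl) at C4 (both C4 epimers) | CCCCCCCCS(=O)(=O)NNCC1(C)CCC=C2C(=O)O[C@@]3(C)CC[C@@H]1[C@@H]23 | intermediate
10 | lactone of (1S,3aR,8aS)-1-hydroxy-1,4,4-trimethyl-1,2,3,3a,4,5,6,8a-octahydroazulene-8-carboxylic acid | CC1(C)CCC=C2C(=O)O[C@@]3(C)CC[C@@H]1[C@@H]23 | intermediate
11 | lactol of 10 (hemiacetal carbon as a mixture) | CC1(C)CCC=C2C(O)O[C@@]3(C)CC[C@@H]1[C@@H]23 | intermediate
12 | tosylhydrazone of (1S,3aR,8aS)-1-hydroxy-1,4,4-trimethyl-1,2,3,3a,4,5,6,8a-octahydroazulene-8-carbaldehyde (C=N geometry open) | Cc1ccc(cc1)S(=O)(=O)NN=CC1=CCCC(C)(C)[C@@H]2CC[C@@](O)(C)[C@H]12 | intermediate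
13 | (1S,3aR,8aS)-8-(diazenylmethyl)-1,4,4-trimethyl-1,2,3,3a,4,5,6,8a-octahydroazulen-1-ol | N=NCC1=CCCC(C)(C)[C@@H]2CC[C@@](O)(C)[C@H]12 | intermediate
14 | (1S,3aR,8aS)-1,4,4-trimethyl-8-methylidenedecahydroazulen-1-ol | C=C1CCCC(C)(C)[C@@H]2CC[C@@](O)(C)[C@H]12 | intermediate
15 | methyl (1S,3aR,8aS)-1,4,4-trimethyl-8-methylidenedecahydroazulen-1-yl oxalate | C=C1CCCC(C)(C)[C@@H]2CC[C@@](OC(=O)C(=O)OC)(C)[C@H]12 | intermediate
16 | cesium (1S,3aR,8aS)-1,4,4-trimethyl-8-methylidenedecahydroazulen-1-yl oxalate | C=C1CCCC(C)(C)[C@@H]2CC[C@@](OC(=O)C(=O)[O-])(C)[C@H]12.[Cs+] | intermediate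
17 | (5S)-5-{[(1S,2R,5S)-2-isopropyl-5-methylcyclohexyl]oxy}furan-2(5H)-one | O=C1C=C[C@@H](O[C@H]2C[C@@H](C)CC[C@@H]2C(C)C)O1 | starting material
18 | (4R,5S)-5-(d-menthyloxy)-4-[(1R,3aR,8aS)-1,4,4-trimethyl-8-methylidenedecahydroazulen-1-yl]dihydrofuran-2(3H)-one (4,5-trans) | C=C1CCCC(C)(C)[C@@H]2CC[C@@](C)([C@@H]3[C@@H](O[C@H]4C[C@@H](C)CC[C@@H]4C(C)C)OC(=O)C3)[C@H]12 | intermediate
19 | (3R,4R,5S)-3-{[(4-methoxybenzyl)oxy]methyl}-5-(d-menthyloxy)-4-[(1R,3aR,8aS)-hydroazulenyl]dihydrofuran-2(3H)-one (3,4-trans, 4,5-trans) | C=C1CCCC(C)(C)[C@@H]2CC[C@@](C)([C@@H]3[C@@H](O[C@H]4C[C@@H](C)CC[C@@H]4C(C)C)OC(=O)[C@H]3COCc3ccc(OC)cc3)[C@H]12 | intermediate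
20 | potassium 4-hydroxy-2-{[(4-methoxybenzyl)oxy]methyl}-3-[(1R,3aR,8aS)-hydroazulenyl]butanoate (ring-opened form of 21) | C=C1CCCC(C)(C)[C@@H]2CC[C@@](C)([C@H](CO)[C@H](COCc3ccc(OC)cc3)C(=O)[O-])[C@H]12.[K+] | intermediate
21 | (3R,4R)-3-{[(4-methoxybenzyl)oxy]methyl}-4-[(1R,3aR,8aS)-1,4,4-trimethyl-8-methylidenedecahydroazulen-1-yl]dihydrofuran-2(3H)-one (trans) | C=C1CCCC(C)(C)[C@@H]2CC[C@@](C)([C@@H]3COC(=O)[C@H]3COCc3ccc(OC)cc3)[C@H]12 | intermediate
22 | lithium alkoxide of the ring-opened dibromomethyl ketone from 21 | C=C1CCCC(C)(C)[C@@H]2CC[C@@](C)([C@H](C[O-])[C@H](COCc3ccc(OC)cc3)C(=O)C(Br)Br)[C@H]12.[Li+] | intermediate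
23 | dilithium ynolate alkoxide from 22 | C=C1CCCC(C)(C)[C@@H]2CC[C@@](C)([C@H](C[O-])[C@H](COCc3ccc(OC)cc3)C#C[O-])[C@H]12.[Li+].[Li+] | intermediate
24 | (4R,5R)-4-{[(4-methoxybenzyl)oxy]methyl}-5-[(1R,3aR,8aS)-hydroazulenyl]tetrahydro-2H-pyran-2-one (trans) | C=C1CCCC(C)(C)[C@@H]2CC[C@@](C)([C@@H]3COC(=O)C[C@H]3COCc3ccc(OC)cc3)[C@H]12 | intermediate
25 | (3R,4R,5R)-3-hydroxy-4-{[(4-methoxybenzyl)oxy]methyl}-5-[(1R,3aR,8aS)-hydroazulenyl]tetrahydro-2H-pyran-2-one (3,4-trans, 4,5-trans) | C=C1CCCC(C)(C)[C@@H]2CC[C@@](C)([C@@H]3COC(=O)[C@H](O)[C@H]3COCc3ccc(OC)cc3)[C@H]12 | intermediate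
26 | (3R,4R,5R)-3-hydroxy-4-(hydroxymethyl)-5-[(1R,3aR,8aS)-hydroazulenyl]tetrahydro-2H-pyran-2-one | C=C1CCCC(C)(C)[C@@H]2CC[C@@](C)([C@@H]3COC(=O)[C@H](O)[C@H]3CO)[C@H]12 | intermediate
27 | (3S,4R,5R)-3-acetoxy-4-(acetoxymethyl)-5-[(1R,3aR,8aS)-1,4,4-trimethyl-8-methylidenedecahydroazulen-1-yl]tetrahydro-2H-pyran-2-one | C=C1CCCC(C)(C)[C@@H]2CC[C@@](C)([C@@H]3COC(=O)[C@@H](OC(C)=O)[C@H]3COC(C)=O)[C@H]12 | target

**Count.** Total steps: 16. Longest linear sequence: 16 steps, from 1 to 27; compounds 3, 7 and 17 are bought.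

**Steps most likely to fail**

Step 5. Propyne may insert with its methyl group toward C5 instead of C4, because methyl is only a weak steric director. The rhodacycle may also collapse to a diene by β-hydride elimination before the alkyne is taken up. The fallback sets out from 6 and comes back at 10. The cycloaddition is run with tert-butyldimethyl(prop-2-yn-1-yloxy)silane, a bulkier ether-bearing alkyne that should place its substituent next to the former cyclopropane carbon, to give the C4-(silyloxymethyl) dienyl lactone F1. Fluoride (Bu4NF, THF) gives the allylic alcohol F2. Reductive allylic transposition with 2-nitrobenzenesulfonylhydrazide, PPh3 and DEAD moves the double bond out of the ring and gives the C4-methylidene lactone F3. The hydrogen-atom-transfer hydromethylation of step 6, now on a 1,1-disubstituted alkene, should then give 10 by way of 9.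

Step 6. Reversible hydrogen-atom transfer may walk the C4=C5 double bond toward the ring fusion, and capture of the hindered tertiary radical by the hydrazone may be slow. The fallback sets out from 8 and comes back at 10 by ionic chemistry. Markovnikov addition of dry HCl (CH2Cl2, −78 °C) to the trisubstituted alkene gives the tertiary chloride F4. Exchange of chloride for methyl with Me2TiCl2 (from Me2Zn and TiCl4, CH2Cl2, −78 → −30 °C), which tolerates the lactone, gives 10.

Step 13. The amide base may deprotonate the α-branched lactone instead of letting the carbenoid add, and the ynolate may be lost by oligomerisation on warming. The fallback sets out from 21 and comes back at 24 by a stepwise Arndt–Eistert-type ring expansion. Lithiated trimethylsilyldiazomethane (Me3SiCHN2, n-BuLi, THF, −78 °C, aqueous work-up) opens the lactone to the δ-hydroxy α-diazo ketone F5. Wolff rearrangement promoted by silver benzoate (PhCO2Ag) and Et3N, with capture of the ketene by the primary hydroxyl, gives 24.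

Further compounds
F1 | step 5 | lactone of (1S,3aR,8aS)-4-{[(tert-butyldimethylsilyl)oxy]methyl}-1-hydroxy-1-methyl-1,2,3,3a,6,8a-hexahydroazulene-8-carboxylic acid | CC(C)(C)[Si](C)(C)OCC1=CCC=C2C(=O)O[C@@]3(C)CC[C@@H]1[C@@H]23
F2 | step 5 | lactone of (1S,3aR,8aS)-1-hydroxy-4-(hydroxymethyl)-1-methyl-1,2,3,3a,6,8a-hexahydroazulene-8-carboxylic acid | OCC1=CCC=C2C(=O)O[C@@]3(C)CC[C@@H]1[C@@H]23
F3 | step 5 | lactone of (1S,3aR,8aS)-1-hydroxy-1-methyl-4-methylidene-1,2,3,3a,4,5,6,8a-octahydroazulene-8-carboxylic acid | C=C1CCC=C2C(=O)O[C@@]3(C)CC[C@@H]1[C@@H]23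
F4 | step 6 | lactone of (1S,3aR,8aS)-4-chloro-1-hydroxy-1,4-dimethyl-1,2,3,3a,4,5,6,8a-octahydroazulene-8-carboxylic acid (C4 epimers) | CC1(Cl)CCC=C2C(=O)O[C@@]3(C)CC[C@@H]1[C@@H]23
F5 | step 13 | 1-diazo-5-hydroxy-3-{[(4-methoxybenzyl)oxy]methyl}-4-[(1R,3aR,8aS)-1,4,4-trimethyl-8-methylidenedecahydroazulen-1-yl]pentan-2-one | C=C1CCCC(C)(C)[C@@H]2CC[C@@](C)([C@H](CO)[C@H](COCc3ccc(OC)cc3)C(=O)C=[N+]=[N-])[C@H]12
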